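**Retrosynthetic overview**
1. The last ring made is pyran ring F of the lower isoflavan (unit 2: benzo ring D, 3-aryl ring E, pyran ring F). It is closed through C4–C4a on the finished 4-arylisoflavan (unit 1: benzo ring A, 3-aryl ring B, pyran ring C) by a tandem semipinacol 1,2-aryl shift/Friedel–Crafts hydroxyalkylation of an acyclic ArO–CH2–CH(OMs)–CH(OH)–Ar chain; global hydrogenolysis then gives the target.
2. Enabling feature: C4a of the resorcinol ring D is ortho to O1 and para to the 7-oxygen, so it is the most nucleophilic carbon of that ring. C3 carries the 2,4-dioxygenated ring E, an excellent migrating group, so the linear chain rearranges with inversion at C3 to a 2-aryl aldehyde whose C4 carbonyl is captured by C4a.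
3. Unit 1 comes from the same cascade and the same (S)-mesyloxy aldehyde. Its C4 is arylated 3,4-trans by acid opening of a temporary pterocarpan ring with 2-bromo-5-methoxyphenol (the future ring E), whose bromine is the handle for the unit 2 chain.
4. Ring order: rings A and D come from 3-(benzyloxy)phenol and rings B and E from bromophenols; then ring C (step 7), the temporary furan ring (step 8, reopened in step 9), and ring F (step 12).
5. Both C3 stereocentres derive from methyl (S)-glycidate; C4 of unit 1 is set by anti attack on the C4 cation.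

Key step: step 12

Remark: the SMILES is read as (3R,4S)-trans for unit 1 (the 4-arylisoflavan) and 3R for unit 2 (the 7,2'-dihydroxy-4'-methoxyisoflavan); isoflavan numbering is used for both units.

**Route**

Step 1
Reactants: 1 3-(benzyloxy)phenol; 2 methyl (2S)-oxirane-2-carboxylate
Product: 3 methyl (2S)-3-[3-(benzyloxy)phenoxy]-2-hydroxypropanoate
Conditions: CsF (cat.), DMF, 60 °C
Reagents that add atoms: none
Why: Phenoxide opens the glycidate at its unsubstituted C3 (SN2 epoxide ring-opening), so the C2 stereocentre of 2 is untouched and 3 should be 2S.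

Step 2
Reactants: 3 methyl (2S)-3-[3-(benzyloxy)phenoxy]-2-hydroxypropanoate
Product: 4 methyl (2S)-3-[3-(benzyloxy)phenoxy]-2-[(methylsulfonyl)oxy]propanoate
Conditions: MsCl, Et3N, CH2Cl2, −10 °C
Reagents that add atoms: methanesulfonyl chloride CS(=O)(=O)Cl
Why: O-Mesylation of a secondary alcohol proceeds with retention at carbon, and at low temperature the ester α-hydrogen should not be acidic enough for loss of the aryloxide.

Step 3
Reactants: 4 methyl (2S)-3-[3-(benzyloxy)phenoxy]-2-[(methylsulfonyl)oxy]propanoate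
Product: 5 (2S)-3-[3-(benzyloxy)phenoxy]-1-oxopropan-2-yl methanesulfonate
Conditions: i-Bu2AlH (1.1 equiv), CH2Cl2, −78 °C; MeOH, then aq. potassium sodium tartrate, 0 °C; used crude at once
Reagents that add atoms: none
Why: Partial ester reduction with i-Bu2AlH stops at the aldehyde level because the α-oxygenated tetrahedral aluminium hemiacetal is stable at −78 °C, and the cold, non-basic work-up should leave the 2S centre and the β-aryloxy group untouched.

Step 4
Reactants: 6 3,4-dimethoxyphenol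
Product: 7 2-bromo-4,5-dimethoxyphenol
Conditions: NBS, MeCN, −20 → 0 °C
Reagents that add atoms: N-bromosuccinimide O=C1CCC(=O)N1Br
Why: Electrophilic aromatic bromination should occur ortho to OH and para to the 3-methoxy group, the most activated unhindered position.

Step 5
Reactants: 7 2-bromo-4,5-dimethoxyphenol
Product: 8 1-(benzyloxy)-2-bromo-4,5-dimethoxybenzene
Conditions: BnBr, K2CO3, DMF, rt
Reagents that add atoms: benzyl bromide BrCc1ccccc1
Why: Williamson O-benzylation of the phenoxide.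

Step 6
Reactants: 5 (2S)-3-[3-(benzyloxy)phenoxy]-1-oxopropan-2-yl methanesulfonate; 8 1-(benzyloxy)-2-bromo-4,5-dimethoxybenzene
Product: 10 (1RS,2S)-1-[2-(benzyloxy)-4,5-dimethoxyphenyl]-3-[3-(benzyloxy)phenoxy]-1-hydroxypropan-2-yl methanesulfonate, via aryl Grignard reagent 9 (not isolated)
Conditions: 8, Mg, THF, 40 °C; then added to 5, THF–CH2Cl2, −78 → −40 °C; aq. NH4Cl
Reagents that add atoms: none
Why: Grignard 1,2-addition to the α-sulfonyloxy aldehyde at low temperature should outrun enolisation; the carbinol centre forms without control, which is harmless because it becomes the sp2 aldehyde carbon in step 7, and the C–OMs centre stays 2S.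

Step 7
Reactants: 10 (1RS,2S)-1-[2-(benzyloxy)-4,5-dimethoxyphenyl]-3-[3-(benzyloxy)phenoxy]-1-hydroxypropan-2-yl methanesulfonate
Product: 12 (3R,4RS)-7-(benzyloxy)-3-[2-(benzyloxy)-4,5-dimethoxyphenyl]chroman-4-ol, via aryl aldehyde 11 (not isolated)
Conditions: Me2AlCl (3 equiv), CH2Cl2, −78 → −20 °C
Reagents that add atoms: none
Why: Proposed new method: the tandem of step 12 run first on the simpler substrate — Me2AlCl-induced semipinacol 1,2-shift of the 2-(benzyloxy)-4,5-dimethoxyphenyl group with inversion at the mesylate carbon (closest known reaction: Suzuki–Tsuchihashi rearrangement of 2-mesyloxy alcohols with Et3Al) gives aldehyde 11, and Lewis-acid Friedel–Crafts hydroxyalkylation para to the benzyloxy group then closes ring C through C4–C4a (6-exo-trig); C3 becomes R by inversion of the 2S carbon, and C4 forms as a mixture that is ionised in steps 8 and 9.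

Step 8
Reactants: 12 (3R,4RS)-7-(benzyloxy)-3-[2-(benzyloxy)-4,5-dimethoxyphenyl]chroman-4-ol
Product: 14 (6aR,11aR)-3-hydroxy-8,9-dimethoxypterocarpan, via isoflavan triol 13 (not isolated)
Conditions: H2 (1 atm), Pd/C, EtOAc, NaHCO3 (solid), rt; filter; then HCl (cat.), EtOAc–EtOH, rt
Reagents that add atoms: none
Why: Hydrogenolysis of the two aryl benzyl ethers under non-acidic conditions should leave the benzylic C4–OH in place, and acid-catalysed cyclodehydration (SN1 at C4, capture by the 2'-OH) then gives the pterocarpan, whose 5/6 ring fusion can only be cis, so C11a follows C6a.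

Step 9
Reactants: 14 (6aR,11aR)-3-hydroxy-8,9-dimethoxypterocarpan; 15 2-bromo-5-methoxyphenol
Product: 16 (3R,4S)-4-(5-bromo-4-hydroxy-2-methoxyphenyl)-3-(2-hydroxy-4,5-dimethoxyphenyl)chroman-7-ol
Conditions: 15 (5 equiv), TsOH·H2O (20 mol %), HFIP–CH2Cl2, 0 °C → rt
Reagents that add atoms: none
Why: Acid opens the benzylic aryl ether of the pterocarpan to the 7-hydroxy-stabilised C4 cation (pterocarpan-as-electrophile Friedel–Crafts alkylation, SN1), which 15 should capture through its only carbon that is para to OH and ortho to OMe, from the face anti to the C3 aryl group, setting C4 as S (3,4-trans).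

Step 10
Reactants: 16 (3R,4S)-4-(5-bromo-4-hydroxy-2-methoxyphenyl)-3-(2-hydroxy-4,5-dimethoxyphenyl)chroman-7-ol
Product: 17 (3R,4S)-7-(benzyloxy)-4-[4-(benzyloxy)-5-bromo-2-methoxyphenyl]-3-[2-(benzyloxy)-4,5-dimethoxyphenyl]chromane
Conditions: BnBr (4 equiv), K2CO3, DMF, 50 °C
Reagents that add atoms: benzyl bromide BrCc1ccccc1
Why: Williamson O-benzylation of the three phenols protects them for the organometallic and Lewis-acid steps.

Step 11
Reactants: 17 (3R,4S)-7-(benzyloxy)-4-[4-(benzyloxy)-5-bromo-2-methoxyphenyl]-3-[2-(benzyloxy)-4,5-dimethoxyphenyl]chromane; 5 (2S)-3-[3-(benzyloxy)phenoxy]-1-oxopropan-2-yl methanesulfonate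
Product: 20 (1RS,2S)-1-{2-(benzyloxy)-5-[(3R,4S)-7-(benzyloxy)-3-[2-(benzyloxy)-4,5-dimethoxyphenyl]chroman-4-yl]-4-methoxyphenyl}-3-[3-(benzyloxy)phenoxy]-1-hydroxypropan-2-yl methanesulfonate, via aryllithium 18 (not isolated), via aryl Grignard reagent 19 (not isolated)
Conditions: 17, n-BuLi, THF, −78 °C; MgBr2·OEt2, −78 °C; then freshly prepared 5 (1.5 equiv) in THF, −78 → −40 °C; aq. NH4Cl
Reagents that add atoms: none
Why: Bromine–lithium exchange, transmetalation to the less basic Grignard reagent and 1,2-addition to aldehyde 5 should give 20; the carbinol centre is again uncontrolled and irrelevant, and the C–OMs centre is 2S.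

Step 12
Reactants: 20 (1RS,2S)-1-{2-(benzyloxy)-5-[(3R,4S)-7-(benzyloxy)-3-[2-(benzyloxy)-4,5-dimethoxyphenyl]chroman-4-yl]-4-methoxyphenyl}-3-[3-(benzyloxy)phenoxy]-1-hydroxypropan-2-yl methanesulfonate
Product: 22 (3R,4RS)-7-(benzyloxy)-3-{2-(benzyloxy)-5-[(3R,4S)-7-(benzyloxy)-3-[2-(benzyloxy)-4,5-dimethoxyphenyl]chroman-4-yl]-4-methoxyphenyl}chroman-4-ol, via aryl aldehyde 21 (not isolated)
Conditions: Me2AlCl (3.5 equiv), CH2Cl2, −78 → −20 °C
Reagents that add atoms: none
Why: Proposed new method: Me2AlCl turns the carbinol into an aluminium alkoxide (methane is lost) and activates the mesylate, so the electron-rich ring E should migrate from C4 to C3 anti-periplanar to the leaving group with inversion at C3 (closest known reaction: Suzuki–Tsuchihashi semipinacol rearrangement of 2-mesyloxy alcohols with organoaluminium reagents), giving the aluminium-bound (R)-2-aryl aldehyde 21. The same Lewis acid then activates the aldehyde for intramolecular Friedel–Crafts hydroxyalkylation (closest precedent: Me2AlCl-promoted aldehyde–arene and aldehyde–ene cyclisations), in which C4a of ring D attacks the C4 carbonyl carbon. Ring F closes in a 6-exo-trig mode through the C4–C4a bond. C3 (R) is fixed by the S configuration of the mesylate carbon, which comes from methyl (S)-glycidate; the new C4 carbinol centre is not controlled and is removed in step 13. The step needs aryl rather than hydride migration (secured by the 2,4-dioxygenated ring E), attack at the ring D carbon para to the benzyloxy group rather than the carbon between the two oxygens (secured by sterics and para activation), and ring closure faster than enolisation of 21 or methyl transfer from aluminium (secured by six-membered intramolecular capture at low temperature and a reagent without β-hydrogens).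

Step 13
Reactants: 22 (3R,4RS)-7-(benzyloxy)-3-{2-(benzyloxy)-5-[(3R,4S)-7-(benzyloxy)-3-[2-(benzyloxy)-4,5-dimethoxyphenyl]chroman-4-yl]-4-methoxyphenyl}chroman-4-ol
Product: 23 (3R,4S)-4-{4-hydroxy-5-[(3R)-7-hydroxychroman-3-yl]-2-methoxyphenyl}-3-(2-hydroxy-4,5-dimethoxyphenyl)chroman-7-ol
Conditions: H2 (3 atm), Pd(OH)2/C, EtOAc–EtOH, AcOH, rt
Reagents that add atoms: none
Why: Hydrogenolysis should cleave the four aryl benzyl ethers and, with the weak acid, the benzylic C4–OH of ring F (activated by the para 7-oxygen), taking C4 to the CH2 level, while the mild acidity should keep dehydration towards the isoflav-3-ene, the only path that could erode C3, from competing.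

**Compound list**
1 | 3-(benzyloxy)phenol | Oc1cccc(OCc2ccccc2)c1 | starting material
2 | methyl (2S)-oxirane-2-carboxylate | COC(=O)[C@@H]1CO1 | starting material
3 | methyl (2S)-3-[3-(benzyloxy)phenoxy]-2-hydroxypropanoate | COC(=O)[C@@H](O)COc1cccc(OCc2ccccc2)c1 | intermediate
4 | methyl (2S)-3-[3-(benzyloxy)phenoxy]-2-[(methylsulfonyl)oxy]propanoate | COC(=O)[C@@H](OS(C)(=O)=O)COc1cccc(OCc2ccccc2)c1 | intermediate
5 | (2S)-3-[3-(benzyloxy)phenoxy]-1-oxopropan-2-yl methanesulfonate | O=C[C@@H](OS(C)(=O)=O)COc1cccc(OCc2ccccc2)c1 | intermediate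
6 | 3,4-dimethoxyphenol | COc1ccc(O)cc1OC | starting material
7 | 2-bromo-4,5-dimethoxyphenol | COc1cc(O)c(Br)cc1OC | intermediate
8 | 1-(benzyloxy)-2-bromo-4,5-dimethoxybenzene | COc1cc(Br)c(OCc2ccccc2)cc1OC | intermediate
9 | [2-(benzyloxy)-4,5-dimethoxyphenyl]magnesium bromide | COc1cc([Mg]Br)c(OCc2ccccc2)cc1OC | intermediate
10 | (1RS,2S)-1-[2-(benzyloxy)-4,5-dimethoxyphenyl]-3-[3-(benzyloxy)phenoxy]-1-hydroxypropan-2-yl methanesulfonate | COc1cc(C(O)[C@@H](OS(C)(=O)=O)COc2cccc(OCc3ccccc3)c2)c(OCc2ccccc2)cc1OC | intermediate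
11 | (2R)-2-[2-(benzyloxy)-4,5-dimethoxyphenyl]-3-[3-(benzyloxy)phenoxy]propanal | O=C[C@@H](COc1cccc(OCc2ccccc2)c1)c1cc(OC)c(OC)cc1OCc1ccccc1 | intermediate
12 | (3R,4RS)-7-(benzyloxy)-3-[2-(benzyloxy)-4,5-dimethoxyphenyl]chroman-4-ol | OC1c2ccc(OCc3ccccc3)cc2OC[C@H]1c1cc(OC)c(OC)cc1OCc1ccccc1 | intermediate
13 | (3R,4RS)-3-(2-hydroxy-4,5-dimethoxyphenyl)chromane-4,7-diol | OC1c2ccc(O)cc2OC[C@H]1c1cc(OC)c(OC)cc1O | intermediate
14 | (6aR,11aR)-3-hydroxy-8,9-dimethoxypterocarpan | O1[C@H]2c3ccc(O)cc3OC[C@H]2c2cc(OC)c(OC)cc12 | intermediate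
15 | 2-bromo-5-methoxyphenol | COc1ccc(Br)c(O)c1 | starting material
16 | (3R,4S)-4-(5-bromo-4-hydroxy-2-methoxyphenyl)-3-(2-hydroxy-4,5-dimethoxyphenyl)chroman-7-ol | COc1cc(O)c([C@@H]2COc3cc(O)ccc3[C@H]2c2cc(Br)c(O)cc2OC)cc1OC | intermediate
17 | (3R,4S)-7-(benzyloxy)-4-[4-(benzyloxy)-5-bromo-2-methoxyphenyl]-3-[2-(benzyloxy)-4,5-dimethoxyphenyl]chromane | COc1cc(OCc5ccccc5)c([C@@H]2COc3cc(OCc4ccccc4)ccc3[C@H]2c2cc(Br)c(OCc6ccccc6)cc2OC)cc1OC | intermediate
18 | {2-(benzyloxy)-5-[(3R,4S)-7-(benzyloxy)-3-[2-(benzyloxy)-4,5-dimethoxyphenyl]chroman-4-yl]-4-methoxyphenyl}lithium | COc1cc(OCc5ccccc5)c([C@@H]2COc3cc(OCc4ccccc4)ccc3[C@H]2c2cc([Li])c(OCc6ccccc6)cc2OC)cc1OC | intermediate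
19 | {2-(benzyloxy)-5-[(3R,4S)-7-(benzyloxy)-3-[2-(benzyloxy)-4,5-dimethoxyphenyl]chroman-4-yl]-4-methoxyphenyl}magnesium bromide | COc1cc(OCc5ccccc5)c([C@@H]2COc3cc(OCc4ccccc4)ccc3[C@H]2c2cc([Mg]Br)c(OCc6ccccc6)cc2OC)cc1OC | intermediate
20 | (1RS,2S)-1-{2-(benzyloxy)-5-[(3R,4S)-7-(benzyloxy)-3-[2-(benzyloxy)-4,5-dimethoxyphenyl]chroman-4-yl]-4-methoxyphenyl}-3-[3-(benzyloxy)phenoxy]-1-hydroxypropan-2-yl methanesulfonate | COc1cc(OCc5ccccc5)c([C@@H]2COc3cc(OCc4ccccc4)ccc3[C@H]2c2cc(C(O)[C@@H](OS(C)(=O)=O)COc7cccc(OCc8ccccc8)c7)c(OCc6ccccc6)cc2OC)cc1OC | intermediate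
21 | (2R)-2-{2-(benzyloxy)-5-[(3R,4S)-7-(benzyloxy)-3-[2-(benzyloxy)-4,5-dimethoxyphenyl]chroman-4-yl]-4-methoxyphenyl}-3-[3-(benzyloxy)phenoxy]propanal | COc1cc(OCc5ccccc5)c([C@@H]2COc3cc(OCc4ccccc4)ccc3[C@H]2c2cc([C@@H](C=O)COc7cccc(OCc8ccccc8)c7)c(OCc6ccccc6)cc2OC)cc1OC | intermediate
22 | (3R,4RS)-7-(benzyloxy)-3-{2-(benzyloxy)-5-[(3R,4S)-7-(benzyloxy)-3-[2-(benzyloxy)-4,5-dimethoxyphenyl]chroman-4-yl]-4-methoxyphenyl}chroman-4-ol | COc1cc(OCc5ccccc5)c([C@@H]2COc3cc(OCc4ccccc4)ccc3[C@H]2c2cc([C@@H]3COc7cc(OCc8ccccc8)ccc7C3O)c(OCc6ccccc6)cc2OC)cc1OC | intermediate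
23 | (3R,4S)-4-{4-hydroxy-5-[(3R)-7-hydroxychroman-3-yl]-2-methoxyphenyl}-3-(2-hydroxy-4,5-dimethoxyphenyl)chroman-7-ol | COc1cc(O)c([C@@H]2COc3cc(O)ccc3[C@H]2c2cc([C@@H]3COc4cc(O)ccc4C3)c(O)cc2OC)cc1OC | target

**Step count and risks**

Total step count: 13. Longest linear sequence: 11 steps (1, 2, 3, 6, 7, 8, 9, 10, 11, 12, 13).

Steps most likely to fail:

Step 12 (labelled, late-stage). The tandem may break down through hydride instead of aryl migration, enolisation (racemisation) of the aluminium-bound aldehyde before ring closure, methyl transfer from aluminium to the aldehyde, or ring closure at the carbon between the two oxygens of ring D. Fallback, setting out from 20 and coming back at 22: 20 would be rearranged alone with Et3Al (CH2Cl2, −78 °C, the known Suzuki–Tsuchihashi conditions) and aldehyde 21 isolated. Oxidation (NaClO2, NaH2PO4, 2-methyl-2-butene) would give the carboxylic acid F1. Ring F would then be closed through the same C4–C4a bond by intramolecular Friedel–Crafts acylation ((COCl)2, cat. DMF; then SnCl4, CH2Cl2, −40 °C) to the isoflavanone F2, whose C3 is configurationally labile. Transfer hydrogenation with dynamic kinetic resolution (RuCl[(R,R)-TsDPEN](p-cymene), HCO2H–Et3N; sense of induction expected by analogy with aryl ketones) should give the cis (3R,4R) alcohol F3, which is one of the two C4 epimers that make up 22 and enters step 13 as such.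

Step 7 (labelled). The same processes may interfere on the unit 1 substrate. Fallback, setting out from 10 and coming back at 12: Et3Al rearrangement of 10 and isolation of aldehyde 11, oxidation as above to the carboxylic acid F4, Friedel–Crafts acylation to the isoflavanone F5, and transfer hydrogenation with dynamic kinetic resolution to the cis (3R,4R) alcohol F6, a C4 epimer contained in 12, which enters step 8 unchanged.

Step 11. The basic aryl-metal may enolise aldehyde 5 or trigger loss of its β-aryloxide, the aldehyde may degrade between its preparation and use, and the product alkoxide may close onto the mesylate to give an epoxide. Fallback, setting out from 3 (with 17) and coming back at 20: 3 would be converted into the Weinreb amide F7 (MeNH(OMe)·HCl, i-PrMgCl, THF, −20 °C). Its hydroxyl would be deprotonated with i-PrMgCl and aryllithium 18 (from 17 and n-BuLi) added to give the hydroxy ketone F8. Mesylation (MsCl, Et3N) would give the mesyloxy ketone F9, and reduction with i-Bu2AlH (CH2Cl2, −78 °C), the original way of making Suzuki–Tsuchihashi substrates, should give 20.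

Further compounds
F1 | step 12 | (2R)-2-{2-(benzyloxy)-5-[(3R,4S)-7-(benzyloxy)-3-[2-(benzyloxy)-4,5-dimethoxyphenyl]chroman-4-yl]-4-methoxyphenyl}-3-[3-(benzyloxy)phenoxy]propanoic acid | COc1cc(OCc5ccccc5)c([C@@H]2COc3cc(OCc4ccccc4)ccc3[C@H]2c2cc([C@@H](C(=O)O)COc7cccc(OCc8ccccc8)c7)c(OCc6ccccc6)cc2OC)cc1OC
F2 | step 12 | (3RS)-7-(benzyloxy)-3-{2-(benzyloxy)-5-[(3R,4S)-7-(benzyloxy)-3-[2-(benzyloxy)-4,5-dimethoxyphenyl]chroman-4-yl]-4-methoxyphenyl}chroman-4-one | COc1cc(OCc5ccccc5)c([C@@H]2COc3cc(OCc4ccccc4)ccc3[C@H]2c2cc(C3COc7cc(OCc8ccccc8)ccc7C3=O)c(OCc6ccccc6)cc2OC)cc1OC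
F3 | step 12 | (3R,4R)-7-(benzyloxy)-3-{2-(benzyloxy)-5-[(3R,4S)-7-(benzyloxy)-3-[2-(benzyloxy)-4,5-dimethoxyphenyl]chroman-4-yl]-4-methoxyphenyl}chroman-4-ol | COc1cc(OCc5ccccc5)c([C@@H]2COc3cc(OCc4ccccc4)ccc3[C@H]2c2cc([C@@H]3COc7cc(OCc8ccccc8)ccc7[C@@H]3O)c(OCc6ccccc6)cc2OC)cc1OC
F4 | step 7 | (2R)-2-[2-(benzyloxy)-4,5-dimethoxyphenyl]-3-[3-(benzyloxy)phenoxy]propanoic acid | OC(=O)[C@@H](COc1cccc(OCc2ccccc2)c1)c1cc(OC)c(OC)cc1OCc1ccccc1
F5 | step 7 | (3RS)-7-(benzyloxy)-3-[2-(benzyloxy)-4,5-dimethoxyphenyl]chroman-4-one | O=C1c2ccc(OCc3ccccc3)cc2OCC1c1cc(OC)c(OC)cc1OCc1ccccc1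
F6 | step 7 | (3R,4R)-7-(benzyloxy)-3-[2-(benzyloxy)-4,5-dimethoxyphenyl]chroman-4-ol | O[C@H]1c2ccc(OCc3ccccc3)cc2OC[C@H]1c1cc(OC)c(OC)cc1OCc1ccccc1
F7 | step 11 | (2S)-3-[3-(benzyloxy)phenoxy]-2-hydroxy-N-methoxy-N-methylpropanamide | CON(C)C(=O)[C@@H](O)COc1cccc(OCc2ccccc2)c1
F8 | step 11 | (2S)-1-{2-(benzyloxy)-5-[(3R,4S)-7-(benzyloxy)-3-[2-(benzyloxy)-4,5-dimethoxyphenyl]chroman-4-yl]-4-methoxyphenyl}-3-[3-(benzyloxy)phenoxy]-2-hydroxypropan-1-one | COc1cc(OCc5ccccc5)c([C@@H]2COc3cc(OCc4ccccc4)ccc3[C@H]2c2cc(C(=O)[C@@H](O)COc7cccc(OCc8ccccc8)c7)c(OCc6ccccc6)cc2OC)cc1OC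
F9 | step 11 | (2S)-1-{2-(benzyloxy)-5-[(3R,4S)-7-(benzyloxy)-3-[2-(benzyloxy)-4,5-dimethoxyphenyl]chroman-4-yl]-4-methoxyphenyl}-3-[3-(benzyloxy)phenoxy]-1-oxopropan-2-yl methanesulfonate | COc1cc(OCc5ccccc5)c([C@@H]2COc3cc(OCc4ccccc4)ccc3[C@H]2c2cc(C(=O)[C@@H](OS(C)(=O)=O)COc7cccc(OCc8ccccc8)c7)c(OCc6ccccc6)cc2OC)cc1OC
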